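**Retrosynthetic overview** (flavanone numbering: ring A = C4a to C8a, ring C = O1 to C4, ring B = C1′ to C6′)
1. The target is unmasked from its tris-MOM ether, and the C4 ketone comes from a (2S)-flavan-4-ol, so that the ring-forming step can be run with organolithiums at the alcohol oxidation level.
2. Key disconnection: ring C is opened at the aryl ether bond O1–C8a and both prenyl groups (C8 and C3′) are removed, which leads back to an open-chain (3S)-1,3-diol carrying F on C8a and Br on C8 and C3′.
3. Enabling feature: C8a lies between C4a (which carries the chain C4–C3–C2–O1) and C8 (which needs the prenyl group), and C7 bears oxygen. A C8≡C8a aryne made from C8–Li and C8a–F is therefore attacked by O1 at C8a (six-membered ring C, distal to the C7 oxygen) and leaves the new carbanion on C8.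
4. The diol comes from the symmetric linchpin 2,4-dibromo-3-fluoro-1,5-bis(methoxymethoxy)benzene (mono Br/Li exchange) and an (S)-β-silyloxy aldehyde; the only stereocentre (C2) is set by Noyori–Ikariya transfer hydrogenation of a β-keto ester.
5. Ring order: rings A and B are bought as arenes; ring C is the only ring formed (step 10), in one operation with both prenyl C–C bonds.

Key step: step 10

Assumption: the carbinol centre at C4 is carried as a mixture of both epimers from step 8 to step 10, because step 11 turns it into the carbonyl carbon.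

**Step 1**
Reactants: 1 1-(3-bromo-4-hydroxyphenyl)ethan-1-one
Product: 2 1-[3-bromo-4-(methoxymethoxy)phenyl]ethan-1-one
Conditions: NaH (1.1 equiv), MOMCl, DMF, 0 °C to rt
Reagents that add atoms: chloromethyl methyl ether (MOMCl), COCCl
Why: Williamson-type O-alkylation of the sodium phenoxide, which forms selectively because the phenol is far more acidic than the methyl ketone.

**Step 2**
Reactants: 2 1-[3-bromo-4-(methoxymethoxy)phenyl]ethan-1-one
Product: 3 ethyl 3-[3-bromo-4-(methoxymethoxy)phenyl]-3-oxopropanoate
Conditions: NaH (2.5 equiv), (EtO)2CO, THF, reflux; then AcOH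
Reagents that add atoms: diethyl carbonate, CCOC(=O)OCC
Why: Crossed Claisen condensation of the ketone enolate with non-enolisable diethyl carbonate, driven by deprotonation of the β-keto ester formed; the MOM ether and the aryl bromide are inert to NaH.

**Step 3**
Reactants: 3 ethyl 3-[3-bromo-4-(methoxymethoxy)phenyl]-3-oxopropanoate
Product: 4 ethyl (3S)-3-[3-bromo-4-(methoxymethoxy)phenyl]-3-hydroxypropanoate
Conditions: RuCl[(S,S)-TsDPEN](p-cymene) (1 mol%), HCO2H/Et3N (5:2), EtOAc, 30 °C
Reagents that add atoms: none
Why: Noyori–Ikariya asymmetric transfer hydrogenation of an aryl ketone, in which the (S,S) ligand should deliver hydride to the face that gives the (S) carbinol (the same sense as for acetophenone, aryl group held by a CH/π contact to the arene ligand); ester, aryl bromide and MOM ether are not touched.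

**Step 4**
Reactants: 4 ethyl (3S)-3-[3-bromo-4-(methoxymethoxy)phenyl]-3-hydroxypropanoate
Product: 5 ethyl (3S)-3-[3-bromo-4-(methoxymethoxy)phenyl]-3-[(tert-butyldimethylsilyl)oxy]propanoate
Conditions: TBSCl, imidazole, DMF, rt
Reagents that add atoms: tert-butyldimethylsilyl chloride (TBSCl), CC(C)(C)[Si](C)(C)Cl
Why: Standard imidazole-mediated silylation of a secondary alcohol; the silyl ether blocks retro-aldol cleavage and elimination in the next two steps and leaves the stereocentre untouched.

**Step 5**
Reactants: 5 ethyl (3S)-3-[3-bromo-4-(methoxymethoxy)phenyl]-3-[(tert-butyldimethylsilyl)oxy]propanoate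
Product: 6 (3S)-3-[3-bromo-4-(methoxymethoxy)phenyl]-3-[(tert-butyldimethylsilyl)oxy]propanal
Conditions: i-Bu2AlH (1.1 equiv), CH2Cl2, −78 °C; then aq. potassium sodium tartrate
Reagents that add atoms: none
Why: Half-reduction of an ester with i-Bu2AlH at −78 °C, where the aluminium hemiacetal is stable until work-up and so releases the aldehyde only on quench.

**Step 6**
Reactants: 7 5-fluorobenzene-1,3-diol
Product: 8 1-fluoro-3,5-bis(methoxymethoxy)benzene
Conditions: NaH (2.2 equiv), MOMCl, DMF, 0 °C to rt
Reagents that add atoms: chloromethyl methyl ether (MOMCl), COCCl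
Why: Double Williamson etherification of the bis-phenoxide.

**Step 7**
Reactants: 8 1-fluoro-3,5-bis(methoxymethoxy)benzene
Product: 9 2,4-dibromo-3-fluoro-1,5-bis(methoxymethoxy)benzene
Conditions: NBS (2.05 equiv), MeCN, 0 °C to rt
Reagents that add atoms: N-bromosuccinimide, O=C1CCC(=O)N1Br
Why: Electrophilic aromatic bromination at the two equivalent positions that are ortho to one OMOM group and para to the other, while the position between the two OMOM groups is the most hindered; NBS in MeCN produces no strong acid, so the MOM ethers should survive.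

**Step 8**
Reactants: 9 2,4-dibromo-3-fluoro-1,5-bis(methoxymethoxy)benzene; 6 (3S)-3-[3-bromo-4-(methoxymethoxy)phenyl]-3-[(tert-butyldimethylsilyl)oxy]propanal
Product: 11 (1RS,3S)-1-[3-bromo-2-fluoro-4,6-bis(methoxymethoxy)phenyl]-3-[3-bromo-4-(methoxymethoxy)phenyl]-3-[(tert-butyldimethylsilyl)oxy]propan-1-ol, via aryllithium 10 (not isolated)
Conditions: n-BuLi (1.0 equiv), THF, −78 °C; then 6, −78 °C; then AcOH, −78 °C
Reagents that add atoms: none
Why: Bromine–lithium exchange (faster than any deprotonation) desymmetrises the symmetric dibromide, and the 2-fluoroaryllithium, kept at −78 °C below the temperature of LiF loss, undergoes 1,2-addition to the aldehyde; the new carbinol centre forms as a mixture, which does not matter.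

**Step 9**
Reactants: 11 (1RS,3S)-1-[3-bromo-2-fluoro-4,6-bis(methoxymethoxy)phenyl]-3-[3-bromo-4-(methoxymethoxy)phenyl]-3-[(tert-butyldimethylsilyl)oxy]propan-1-ol
Product: 12 (1RS,3S)-1-[3-bromo-2-fluoro-4,6-bis(methoxymethoxy)phenyl]-3-[3-bromo-4-(methoxymethoxy)phenyl]propane-1,3-diol
Conditions: TBAF, THF, 0 °C to rt
Reagents that add atoms: none
Why: Fluoride-mediated desilylation driven by the strong Si–F bond; aryl MOM ethers, C–Br and the unactivated C–F bond are inert and the (S) centre is not involved.

**Step 10**
Reactants: 12 (1RS,3S)-1-[3-bromo-2-fluoro-4,6-bis(methoxymethoxy)phenyl]-3-[3-bromo-4-(methoxymethoxy)phenyl]propane-1,3-diol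
Product: 16 (2S,4RS)-5,7-bis(methoxymethoxy)-2-[4-(methoxymethoxy)-3-(3-methylbut-2-en-1-yl)phenyl]-8-(3-methylbut-2-en-1-yl)-3,4-dihydro-2H-chromen-4-ol, via tetralithio dialkoxide 13 (not isolated), via aryne 14 (not isolated), via trilithio chromanolate 15 (not isolated)
Conditions: MeLi (2.0 equiv), THF (0.02 M), −78 °C; t-BuLi (4.1 equiv), −78 °C; warm to −30 °C; CuBr·SMe2 (2.2 equiv), −78 to −40 °C; prenyl bromide (4 equiv), −78 to 0 °C; then H2O
Reagents that add atoms: prenyl bromide (1-bromo-3-methylbut-2-ene), CC(C)=CCBr
Why: Proposed new method: MeLi first turns both hydroxyls into lithium alkoxides and t-BuLi then exchanges both aryl bromides (13); on warming, the ring-A lithium at C8 expels fluoride from C8a to give the C8≡C8a aryne 14, the C2 alkoxide adds to C8a, which forms the O1–C8a bond, closes ring C and leaves a new aryllithium at C8 (15), and the two aryllithiums (C8 and C3′) are transmetalated to copper and allylated by prenyl bromide at its CH2 carbon. The closest known reaction types are the base-mediated ring closure of alcohols tethered to halobenzenes through arynes (a known route to chromans), anionic aryne cyclisations in which the newly formed aryllithium is trapped by an electrophile, and nucleophile/electrophile three-component couplings of 3-alkoxyarynes made from fluoroarenes; what is new is their combination on a dialkoxide that carries a second aryllithium, with copper-mediated prenylation as the terminating event. Ring C closes in a 6-exo-dig mode by in-plane attack of the alkoxide oxygen on the aryne carbon next to the tether. No stereocentre is created: the (S) centre at C2 is retained because its C–O bond is never broken (its oxygen is the nucleophile), and C4 remains an epimeric mixture that step 11 erases. The step needs attack at C8a and not C8, intramolecular and not intermolecular capture of the aryne, and C-prenylation at the CH2 terminus of the allyl unit: the three-atom tether (attack at C8 would need a strained bridged ring, the C4 alkoxide a four-membered ring) together with the inductive effect of the C7 oxygen (attack at the distal aryne carbon, carbanion next to oxygen) secures the first, high dilution the second, and arylcopper intermediates beside lithium alkoxides that are unreactive at low temperature the third.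

**Step 11**
Reactants: 16 (2S,4RS)-5,7-bis(methoxymethoxy)-2-[4-(methoxymethoxy)-3-(3-methylbut-2-en-1-yl)phenyl]-8-(3-methylbut-2-en-1-yl)-3,4-dihydro-2H-chromen-4-ol
Product: 17 (2S)-5,7-bis(methoxymethoxy)-2-[4-(methoxymethoxy)-3-(3-methylbut-2-en-1-yl)phenyl]-8-(3-methylbut-2-en-1-yl)-2,3-dihydro-4H-chromen-4-one
Conditions: Dess–Martin periodinane (1.5 equiv), CH2Cl2, 0 °C to rt
Reagents that add atoms: none
Why: Dess–Martin oxidation of a secondary benzylic alcohol under non-basic conditions, so that both C4 epimers converge on the flavanone without enolisation or retro-oxa-Michael opening that would epimerise C2; trisubstituted alkenes and MOM ethers are inert.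

**Step 12**
Reactants: 17 (2S)-5,7-bis(methoxymethoxy)-2-[4-(methoxymethoxy)-3-(3-methylbut-2-en-1-yl)phenyl]-8-(3-methylbut-2-en-1-yl)-2,3-dihydro-4H-chromen-4-one
Product: 18 euchrestaflavanone A, (2S)-5,7-dihydroxy-2-[4-hydroxy-3-(3-methylbut-2-en-1-yl)phenyl]-8-(3-methylbut-2-en-1-yl)-2,3-dihydro-4H-chromen-4-one
Conditions: HCl (1.25 M in MeOH), 40 °C
Reagents that add atoms: none
Why: Acid-catalysed transacetalisation of the three aryl MOM ethers to methanol, a deprotection with close precedent on prenylated flavanones, kept at mild temperature so that the prenyl alkenes are not protonated and ring C is not opened.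

**Compound list**
1 | 1-(3-bromo-4-hydroxyphenyl)ethan-1-one | CC(=O)c1ccc(O)c(Br)c1 | starting material
2 | 1-[3-bromo-4-(methoxymethoxy)phenyl]ethan-1-one | CC(=O)c1ccc(OCOC)c(Br)c1 | intermediate
3 | ethyl 3-[3-bromo-4-(methoxymethoxy)phenyl]-3-oxopropanoate | CCOC(=O)CC(=O)c1ccc(OCOC)c(Br)c1 | intermediate
4 | ethyl (3S)-3-[3-bromo-4-(methoxymethoxy)phenyl]-3-hydroxypropanoate | CCOC(=O)C[C@H](O)c1ccc(OCOC)c(Br)c1 | intermediate
5 | ethyl (3S)-3-[3-bromo-4-(methoxymethoxy)phenyl]-3-[(tert-butyldimethylsilyl)oxy]propanoate | CCOC(=O)C[C@H](O[Si](C)(C)C(C)(C)C)c1ccc(OCOC)c(Br)c1 | intermediate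
6 | (3S)-3-[3-bromo-4-(methoxymethoxy)phenyl]-3-[(tert-butyldimethylsilyl)oxy]propanal | O=CC[C@H](O[Si](C)(C)C(C)(C)C)c1ccc(OCOC)c(Br)c1 | intermediate
7 | 5-fluorobenzene-1,3-diol | Oc1cc(O)cc(F)c1 | starting material
8 | 1-fluoro-3,5-bis(methoxymethoxy)benzene | COCOc1cc(F)cc(OCOC)c1 | intermediate
9 | 2,4-dibromo-3-fluoro-1,5-bis(methoxymethoxy)benzene | COCOc1cc(OCOC)c(Br)c(F)c1Br | intermediate
10 | [3-bromo-2-fluoro-4,6-bis(methoxymethoxy)phenyl]lithium | [Li]c1c(OCOC)cc(OCOC)c(Br)c1F | intermediate
11 | (1RS,3S)-1-[3-bromo-2-fluoro-4,6-bis(methoxymethoxy)phenyl]-3-[3-bromo-4-(methoxymethoxy)phenyl]-3-[(tert-butyldimethylsilyl)oxy]propan-1-ol | OC(C[C@H](O[Si](C)(C)C(C)(C)C)c1ccc(OCOC)c(Br)c1)c1c(F)c(Br)c(OCOC)cc1OCOC | intermediate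
12 | (1RS,3S)-1-[3-bromo-2-fluoro-4,6-bis(methoxymethoxy)phenyl]-3-[3-bromo-4-(methoxymethoxy)phenyl]propane-1,3-diol | OC(C[C@H](O)c1ccc(OCOC)c(Br)c1)c1c(F)c(Br)c(OCOC)cc1OCOC | intermediate
13 | dilithium (1RS,3S)-1-[2-fluoro-3-lithio-4,6-bis(methoxymethoxy)phenyl]-3-[3-lithio-4-(methoxymethoxy)phenyl]propane-1,3-bis(olate) | [Li]OC(C[C@H](O[Li])c1ccc(OCOC)c([Li])c1)c1c(F)c([Li])c(OCOC)cc1OCOC | intermediate
14 | dilithium (1RS,3S)-1-[2,3-didehydro-4,6-bis(methoxymethoxy)phenyl]-3-[3-lithio-4-(methoxymethoxy)phenyl]propane-1,3-bis(olate) (aryne) | [Li]OC(C[C@H](O[Li])c1ccc(OCOC)c([Li])c1)C1=C(OCOC)C=C(OCOC)C#C1 | intermediate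
15 | lithium (2S,4RS)-8-lithio-2-[3-lithio-4-(methoxymethoxy)phenyl]-5,7-bis(methoxymethoxy)-3,4-dihydro-2H-chromen-4-olate | [Li]OC1C[C@@H](c2ccc(OCOC)c([Li])c2)Oc2c([Li])c(OCOC)cc(OCOC)c21 | intermediate
16 | (2S,4RS)-5,7-bis(methoxymethoxy)-2-[4-(methoxymethoxy)-3-(3-methylbut-2-en-1-yl)phenyl]-8-(3-methylbut-2-en-1-yl)-3,4-dihydro-2H-chromen-4-ol | OC1C[C@@H](c2ccc(OCOC)c(CC=C(C)C)c2)Oc2c(CC=C(C)C)c(OCOC)cc(OCOC)c21 | intermediate
17 | (2S)-5,7-bis(methoxymethoxy)-2-[4-(methoxymethoxy)-3-(3-methylbut-2-en-1-yl)phenyl]-8-(3-methylbut-2-en-1-yl)-2,3-dihydro-4H-chromen-4-one | O=C1C[C@@H](c2ccc(OCOC)c(CC=C(C)C)c2)Oc2c(CC=C(C)C)c(OCOC)cc(OCOC)c21 | intermediate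
18 | euchrestaflavanone A, (2S)-5,7-dihydroxy-2-[4-hydroxy-3-(3-methylbut-2-en-1-yl)phenyl]-8-(3-methylbut-2-en-1-yl)-2,3-dihydro-4H-chromen-4-one | CC(C)=CCc1cc([C@@H]2CC(=O)c3c(O)cc(O)c(CC=C(C)C)c3O2)ccc1O | target

**Step count and risks**
Total step count: 12. Longest linear sequence: 10 steps (steps 1 to 5, then 8 to 12); steps 6 and 7 form the two-step branch to the linchpin 9.

Steps most likely to fail:

1. Step 10 (the new method). What may go wrong: capture of the aryne by the ring-B aryllithium or by an alkoxide of a second molecule instead of ring closure, proton transfer that scrambles the lithiated positions before the copper step, or premature protonation of the aryllithiums. The fallback uses known chemistry only and sets out from 11.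
 - After deprotonation of the hydroxyl (MeLi), double bromine–lithium exchange (t-BuLi, −78 °C), transmetalation with CuBr·SMe2 without warming (so that fluoride is kept) and allylation with prenyl bromide should give the diprenylated 2-fluoroaryl carbinol silyl ether F1.
 - Dess–Martin oxidation should give the aryl ketone F2.
 - HF·pyridine in THF should remove the silyl group and give the β-hydroxy ketone F3.
 - Intramolecular nucleophilic aromatic substitution (Cs2CO3, DMF, rt), in which the C2 alkoxide displaces the fluoride that the ortho carbonyl activates, closes the same O1–C8a bond and comes back to the route at 17.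

2. Step 8. What may go wrong: loss of LiF from the 2-fluoroaryllithium (aryne formation) before it adds, exchange of both bromides, or enolisation of the aldehyde followed by β-elimination of the silyloxy group. The fallback reverses the polarity of the fragment union and sets out from 9 and 2.
 - Bromine–magnesium exchange of 9 with i-PrMgCl·LiCl (the arylmagnesium does not lose fluoride at 0 °C) and formylation with DMF should give the benzaldehyde F4.
 - Aldol addition of the lithium enolate of ketone 2 (LDA, THF, −78 °C) to F4 should give the racemic β-hydroxy ketone F5.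
 - Noyori–Ikariya transfer hydrogenation of the aryl ketone of F5 with RuCl[(S,S)-TsDPEN](p-cymene) and HCO2H/Et3N should set the (S) carbinol next to ring B under catalyst control and comes back to the route at 12.

3. Step 7. What may go wrong: loss of regiocontrol (bromination between the two OMOM groups), over-bromination to the tribromide, or acid-induced loss of a MOM group. The fallback replaces electrophilic substitution by directed metalation and sets out from 8.
 - Lithiation with lithium 2,2,6,6-tetramethylpiperidide (THF, −78 °C) at the most acidic C–H, the one between F and OMOM, and quench with 1,2-dibromo-1,1,2,2-tetrachloroethane should give the monobromide F6.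
 - A second lithiation at the remaining position between F and OMOM and the same bromine source comes back to the route at 9.

**Further compounds**
F1 | step 10 | (1RS,3S)-3-[(tert-butyldimethylsilyl)oxy]-1-[2-fluoro-4,6-bis(methoxymethoxy)-3-(3-methylbut-2-en-1-yl)phenyl]-3-[4-(methoxymethoxy)-3-(3-methylbut-2-en-1-yl)phenyl]propan-1-ol | OC(C[C@H](O[Si](C)(C)C(C)(C)C)c1ccc(OCOC)c(CC=C(C)C)c1)c1c(F)c(CC=C(C)C)c(OCOC)cc1OCOC
F2 | step 10 | (3S)-3-[(tert-butyldimethylsilyl)oxy]-1-[2-fluoro-4,6-bis(methoxymethoxy)-3-(3-methylbut-2-en-1-yl)phenyl]-3-[4-(methoxymethoxy)-3-(3-methylbut-2-en-1-yl)phenyl]propan-1-one | O=C(C[C@H](O[Si](C)(C)C(C)(C)C)c1ccc(OCOC)c(CC=C(C)C)c1)c1c(F)c(CC=C(C)C)c(OCOC)cc1OCOC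
F3 | step 10 | (3S)-1-[2-fluoro-4,6-bis(methoxymethoxy)-3-(3-methylbut-2-en-1-yl)phenyl]-3-hydroxy-3-[4-(methoxymethoxy)-3-(3-methylbut-2-en-1-yl)phenyl]propan-1-one | O=C(C[C@H](O)c1ccc(OCOC)c(CC=C(C)C)c1)c1c(F)c(CC=C(C)C)c(OCOC)cc1OCOC
F4 | step 8 | 3-bromo-2-fluoro-4,6-bis(methoxymethoxy)benzaldehyde | O=Cc1c(F)c(Br)c(OCOC)cc1OCOC
F5 | step 8 | (3RS)-3-[3-bromo-2-fluoro-4,6-bis(methoxymethoxy)phenyl]-1-[3-bromo-4-(methoxymethoxy)phenyl]-3-hydroxypropan-1-one | O=C(CC(O)c1c(F)c(Br)c(OCOC)cc1OCOC)c1ccc(OCOC)c(Br)c1
F6 | step 7 | 2-bromo-1-fluoro-3,5-bis(methoxymethoxy)benzene | COCOc1cc(OCOC)c(Br)c(F)c1
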